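The cut is made at the C2–C3 bond of the cyclohexane (ring A), the bond between the CHBr carbon and the C(Cl)CH3 carbon; this vicinal pair is treated as a masked trisubstituted olefin. The key step, a one-pot ring-closing metathesis and ruthenium-catalysed syn-dihydroxylation, closes ring A by forming C2–C3 and sets both carbinol centres on the face anti to the C5 silyl ether. Bromide (inversion at C2) and chloride (retention at C3) then replace the two oxygens. The precursor is an acyclic 1,7-diene, allyl on C6 and methallyl carbinol at C5, that already carries the finished bromo-oxane (ring B), built by asymmetric epoxidation, allyl opening and bromoetherification.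

Key step: step 13

Remark: atoms are numbered as in the bisabolane skeleton (ring A = C1–C6 with Br on C2, Cl/CH3 on C3, OH on C5, junction C6; ring B = O, C7 (CH3), C8 (OAc), C9, C10 (Br), C11 (gem-dimethyl)); TRIP is 3,3'-bis(2,4,6-triisopropylphenyl)-1,1'-binaphthyl-2,2'-diyl hydrogen phosphate, and its (R)-enantiomer is assumed to direct allylboronates to the Re face of aldehydes.

Step 1
Reactants: 1 (E)-4-acetoxy-2-methylbut-2-enal; 2 allylboronic acid pinacol ester
Product: 3 (2E,4S)-4-hydroxy-3-methylhepta-2,6-dien-1-yl acetate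
Conditions: 2 (1.2 equiv), (S)-TRIP (5 mol%), toluene, −30 °C
Reagents that add atoms: allylboronic acid pinacol ester, C=CCB1OC(C)(C)C(C)(C)O1
Why: Chiral phosphoric acid-catalysed allylboration through a chair-like six-membered transition state; the (S)-acid should direct the allyl group to the Si face of the enal and so set C8 as S, while the allylic acetate is inert.

Step 2
Reactants: 3 (2E,4S)-4-hydroxy-3-methylhepta-2,6-dien-1-yl acetate; 4 chlorotriethylsilane
Product: 5 (2E,4S)-3-methyl-4-(triethylsilyloxy)hepta-2,6-dien-1-yl acetate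
Conditions: TESCl, imidazole, DMF, 0 °C
Reagents that add atoms: chlorotriethylsilane, CC[Si](CC)(CC)Cl
Why: Imidazole-promoted silylation of the secondary alcohol masks O8 for the Grignard and oxidation steps with a group that acid methanolysis later removes selectively.

Step 3
Reactants: 5 (2E,4S)-3-methyl-4-(triethylsilyloxy)hepta-2,6-dien-1-yl acetate; 6 2-methyl-2-butene
Product: 7 (2E,4S)-3,7-dimethyl-4-(triethylsilyloxy)octa-2,6-dien-1-yl acetate
Conditions: second-generation Grubbs catalyst (3 mol%), 2-methyl-2-butene (excess), CH2Cl2, 40 °C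
Reagents that add atoms: 2-methyl-2-butene, CC=C(C)C
Why: Olefin cross-metathesis with 2-methyl-2-butene turns the terminal vinyl group into the prenyl-type trisubstituted olefin (C10=C11), and the hindered trisubstituted allylic acetate olefin does not take part.

Step 4
Reactants: 7 (2E,4S)-3,7-dimethyl-4-(triethylsilyloxy)octa-2,6-dien-1-yl acetate
Product: 8 (2E,4S)-3,7-dimethyl-4-(triethylsilyloxy)octa-2,6-dien-1-ol
Conditions: K2CO3, MeOH, 0 °C
Reagents that add atoms: none
Why: Base-catalysed transesterification (methanolysis) frees the primary allylic alcohol needed to direct the epoxidation, and the secondary triethylsilyl ether should survive at 0 °C.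

Step 5
Reactants: 8 (2E,4S)-3,7-dimethyl-4-(triethylsilyloxy)octa-2,6-dien-1-ol; 9 tert-butyl hydroperoxide
Product: 10 {(2R,3S)-3-methyl-3-[(1S)-4-methyl-1-(triethylsilyloxy)pent-3-en-1-yl]oxiran-2-yl}methanol
Conditions: Ti(OiPr)4 (10 mol%), D-(−)-diethyl tartrate (12 mol%), t-BuOOH, 4 Å MS, CH2Cl2, −20 °C
Reagents that add atoms: tert-butyl hydroperoxide, CC(C)(C)OO
Why: Sharpless asymmetric epoxidation of the (E)-allylic alcohol, in which the D-(−)-tartrate should deliver oxygen to the face that gives the (6R,7S)-epoxide under reagent control, the prenyl olefin staying untouched.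

Step 6
Reactants: 10 {(2R,3S)-3-methyl-3-[(1S)-4-methyl-1-(triethylsilyloxy)pent-3-en-1-yl]oxiran-2-yl}methanol; 11 allylmagnesium bromide
Product: 12 (2S,3S,4S)-3,7-dimethyl-2-(prop-2-en-1-yl)-4-(triethylsilyloxy)oct-6-ene-1,3-diol
Conditions: allylMgBr (3 equiv), CuI (10 mol%), THF, −40 to 0 °C
Reagents that add atoms: allylmagnesium bromide, C=CC[Mg]Br
Why: Copper-catalysed SN2 opening of the 2,3-epoxy alcohol at C6, the less substituted epoxide carbon (C7 is fully substituted and flanked by the silyloxy branch), proceeds with inversion, which sets C6 as S and frees the tertiary C7 hydroxyl with its configuration retained.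

Step 7
Reactants: 12 (2S,3S,4S)-3,7-dimethyl-2-(prop-2-en-1-yl)-4-(triethylsilyloxy)oct-6-ene-1,3-diol; 13 2,4,4,6-tetrabromocyclohexa-2,5-dienone (TBCO)
Product: 14 (2S)-2-[(2S,3S,5S)-5-bromo-2,6,6-trimethyl-3-(triethylsilyloxy)oxan-2-yl]pent-4-en-1-ol
Conditions: TBCO (1.1 equiv), CH3NO2, 0 °C, dark
Reagents that add atoms: 2,4,4,6-tetrabromocyclohexa-2,5-dienone, O=C1C(Br)=CC(Br)(Br)C=C1Br
Why: 6-endo (Markovnikov) bromoetherification in which the tertiary C7 hydroxyl opens the bromonium ion of the C10=C11 olefin at C11 through a chair transition state with bromine and the C6 branch equatorial and the C8 silyloxy group axial, which sets C10 as S, while the monosubstituted allyl olefin is much less nucleophilic.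

Step 8
Reactants: 14 (2S)-2-[(2S,3S,5S)-5-bromo-2,6,6-trimethyl-3-(triethylsilyloxy)oxan-2-yl]pent-4-en-1-ol
Product: 15 (2R)-2-[(2S,3S,5S)-5-bromo-2,6,6-trimethyl-3-(triethylsilyloxy)oxan-2-yl]pent-4-enal
Conditions: Dess–Martin periodinane, NaHCO3, CH2Cl2, 0 °C to rt
Reagents that add atoms: none
Why: Dess–Martin oxidation of the primary alcohol under buffered, non-basic conditions should spare the C6 stereocentre (alpha to the new aldehyde, beta to the ring oxygen) from epimerisation and beta-elimination.

Step 9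
Reactants: 15 (2R)-2-[(2S,3S,5S)-5-bromo-2,6,6-trimethyl-3-(triethylsilyloxy)oxan-2-yl]pent-4-enal; 16 2-methylallylboronic acid pinacol ester
Product: 17 (4R,5S)-5-[(2S,3S,5S)-5-bromo-2,6,6-trimethyl-3-(triethylsilyloxy)oxan-2-yl]-2-methylocta-1,7-dien-4-ol
Conditions: 16 (1.5 equiv), (R)-TRIP (10 mol%), toluene, −30 °C
Reagents that add atoms: 2-methylallylboronic acid pinacol ester, CC(=C)CB1OC(C)(C)C(C)(C)O1
Why: Chiral phosphoric acid-catalysed methallylboration in which the (R)-acid directs attack to the Re face and Felkin–Anh control by the large C7 group acts in the same sense (matched case), which sets C5 as R.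

Step 10
Reactants: 17 (4R,5S)-5-[(2S,3S,5S)-5-bromo-2,6,6-trimethyl-3-(triethylsilyloxy)oxan-2-yl]-2-methylocta-1,7-dien-4-ol; 18 tert-butyldimethylsilyl triflate
Product: 19 tert-butyldimethylsilyl ether of 17 at O5 (5R,6S,7S,8S,10S; O8 triethylsilyl ether)
Conditions: TBSOTf, 2,6-lutidine, CH2Cl2, −78 to 0 °C
Reagents that add atoms: tert-butyldimethylsilyl triflate, CC(C)(C)[Si](C)(C)OS(=O)(=O)C(F)(F)F
Why: Silylation of the hindered secondary C5 alcohol with the silyl triflate gives an ether that later shields the upper face of ring A and survives every step up to the last.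

Step 11
Reactants: 19 bis-silyl ether (O5 tert-butyldimethylsilyl, O8 triethylsilyl)
Product: 20 (2S,3S,5S)-5-bromo-2-[(4S,5R)-5-(tert-butyldimethylsilyloxy)-7-methylocta-1,7-dien-4-yl]-2,6,6-trimethyloxan-3-ol
Conditions: PPTS (cat.), MeOH–CH2Cl2, 0 °C
Reagents that add atoms: none
Why: Acid-catalysed methanolysis cleaves the triethylsilyl ether, which is some hundred times more acid-labile than the tert-butyldimethylsilyl ether (selective desilylation).

Step 12
Reactants: 20 (2S,3S,5S)-5-bromo-2-[(4S,5R)-5-(tert-butyldimethylsilyloxy)-7-methylocta-1,7-dien-4-yl]-2,6,6-trimethyloxan-3-ol; 21 acetic anhydride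
Product: 22 (2S,3S,5S)-5-bromo-2-[(4S,5R)-5-(tert-butyldimethylsilyloxy)-7-methylocta-1,7-dien-4-yl]-2,6,6-trimethyloxan-3-yl acetate
Conditions: Ac2O, DMAP, Et3N, CH2Cl2, rt
Reagents that add atoms: acetic anhydride, CC(=O)OC(C)=O
Why: DMAP-catalysed acylation of the hindered secondary C8 alcohol, the only free hydroxyl, installs the acetate of the target at a stage where no other position can compete.

Step 13
Reactants: 22 (2S,3S,5S)-5-bromo-2-[(4S,5R)-5-(tert-butyldimethylsilyloxy)-7-methylocta-1,7-dien-4-yl]-2,6,6-trimethyloxan-3-yl acetate; 23 sodium periodate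
Product: 25 (2S,3S,5S)-5-bromo-2-[(1S,2R,4R,5S)-2-(tert-butyldimethylsilyloxy)-4,5-dihydroxy-4-methylcyclohexyl]-2,6,6-trimethyloxan-3-yl acetate, via cyclohexene 24 (not isolated)
Conditions: second-generation Grubbs catalyst (5 mol%), EtOAc, 60 °C; then NaIO4 (1.5 equiv), CeCl3·7H2O (10 mol%), MeCN–H2O, 0 °C
Reagents that add atoms: sodium periodate, [Na+].[O-]I(=O)(=O)=O
Why: The ruthenium alkylidene engages the monosubstituted olefin of the allyl group first and closes onto the 1,1-disubstituted olefin through a metallacyclobutane, which forms the C2=C3 bond of cyclohexene 24 and expels ethylene (ring-closing metathesis of a 1,7-diene to a six-membered carbocycle, the only ring size open to it). Periodate then converts the spent ruthenium into RuO4, whose concerted [3+2] addition and hydrolysis give the cis-diol, so the closest known reaction type is the one-pot metathesis/ruthenium-catalysed dihydroxylation of dienes. In 24 the large oxanyl group on C6 is equatorial and the C5 silyloxy group is therefore pseudo-axial on the upper face, syn-axial to C3, so RuO4 should add from the open lower face and set C2 (S, OH axial) and C3 (R, OH equatorial, CH3 axial) in one event. The step needs chemoselective initiation at the allyl group, which its lower substitution secures, and a short oxidation at 0 °C with CeCl3 to stop at the diol; silyl ether, acetate, secondary bromide and the fully substituted ether carbons of ring B should be inert to both ruthenium species.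

Step 14
Reactants: 25 cis-2,3-diol; 26 thionyl chloride; 23 sodium periodate
Product: 28 2,3-cyclic sulfate of 25 (2S,3R,5R,6S,7S,8S,10S), via cyclic sulfite 27 (not isolated)
Conditions: SOCl2, Et3N, CH2Cl2, 0 °C; then RuCl3 (cat.), NaIO4, CCl4–MeCN–H2O, 0 °C
Reagents that add atoms: thionyl chloride, O=S(Cl)Cl; sodium periodate, [Na+].[O-]I(=O)(=O)=O
Why: Cyclic sulfite formation on the cis-diol and RuO4 oxidation at sulfur (cyclic sulfate synthesis) turn the diol into a double electrophile without touching either stereocentre.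

Step 15
Reactants: 28 2,3-cyclic sulfate; 29 lithium bromide
Product: 31 (2S,3S,5S)-5-bromo-2-[(1S,2R,4R,5R)-5-bromo-2-(tert-butyldimethylsilyloxy)-4-hydroxy-4-methylcyclohexyl]-2,6,6-trimethyloxan-3-yl acetate, via lithium sulfate monoester 30 (not isolated)
Conditions: LiBr, THF, 60 °C; then H2SO4 (cat.), H2O (2 equiv), THF, rt
Reagents that add atoms: lithium bromide, [Li+].[Br-]
Why: Bromide opens the cyclic sulfate by SN2 at the secondary carbon C2, whose C–O bond is axial, with inversion (Br equatorial and cis to the C6 side chain, C2 becomes R), the tertiary C3–O bond is kept, and the sulfate monoester is then hydrolysed at sulfur with retention (cyclic sulfate opening and acid hydrolysis).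

Step 16
Reactants: 31 trans-diequatorial bromohydrin; 26 thionyl chloride
Product: 33 (2S,3S,5S)-5-bromo-2-[(1S,2R,4R,5R)-5-bromo-2-(tert-butyldimethylsilyloxy)-4-chloro-4-methylcyclohexyl]-2,6,6-trimethyloxan-3-yl acetate, via chlorosulfite 32 (not isolated)
Conditions: SOCl2 (1.5 equiv), CH2Cl2, −20 to 0 °C, no base
Reagents that add atoms: thionyl chloride, O=S(Cl)Cl
Why: The tertiary chlorosulfite ionises and returns chloride to the face it leaves (SNi chlorination with retention), the upper face of the cation being shielded by the syn-axial C5 silyloxy group and the neighbouring C2 bromine, so C3 keeps the heteroatom equatorial and CH3 axial (R).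

Step 17
Reactants: 33 O5-silylated bromochloride
Product: 34 (2S,3S,5S)-5-bromo-2-[(1S,2R,4R,5R)-5-bromo-4-chloro-2-hydroxy-4-methylcyclohexyl]-2,6,6-trimethyloxan-3-yl acetate (target)
Conditions: HF·pyridine, THF, 0 °C to rt
Reagents that add atoms: none
Why: Fluoride-mediated desilylation under slightly acidic conditions should leave the acetate in place (no base-induced acyl migration) and both alkyl halides untouched.

Compound list
1 | (E)-4-acetoxy-2-methylbut-2-enal | CC(=O)OC/C=C(\C)C=O | starting material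
2 | allylboronic acid pinacol ester | C=CCB1OC(C)(C)C(C)(C)O1 | starting material
3 | (2E,4S)-4-hydroxy-3-methylhepta-2,6-dien-1-yl acetate | CC(=O)OC/C=C(\C)[C@@H](O)CC=C | intermediate
4 | chlorotriethylsilane | CC[Si](CC)(CC)Cl | starting material
5 | (2E,4S)-3-methyl-4-(triethylsilyloxy)hepta-2,6-dien-1-yl acetate | CC(=O)OC/C=C(\C)[C@@H](O[Si](CC)(CC)CC)CC=C | intermediate
6 | 2-methyl-2-butene | CC=C(C)C | starting material
7 | (2E,4S)-3,7-dimethyl-4-(triethylsilyloxy)octa-2,6-dien-1-yl acetate | CC(=O)OC/C=C(\C)[C@@H](O[Si](CC)(CC)CC)CC=C(C)C | intermediate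
8 | (2E,4S)-3,7-dimethyl-4-(triethylsilyloxy)octa-2,6-dien-1-ol | OC/C=C(\C)[C@@H](O[Si](CC)(CC)CC)CC=C(C)C | intermediate
9 | tert-butyl hydroperoxide | CC(C)(C)OO | starting material
10 | {(2R,3S)-3-methyl-3-[(1S)-4-methyl-1-(triethylsilyloxy)pent-3-en-1-yl]oxiran-2-yl}methanol | OC[C@H]1O[C@]1(C)[C@@H](O[Si](CC)(CC)CC)CC=C(C)C | intermediate
11 | allylmagnesium bromide | C=CC[Mg]Br | starting material
12 | (2S,3S,4S)-3,7-dimethyl-2-(prop-2-en-1-yl)-4-(triethylsilyloxy)oct-6-ene-1,3-diol | OC[C@H](CC=C)[C@](C)(O)[C@@H](O[Si](CC)(CC)CC)CC=C(C)C | intermediate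
13 | 2,4,4,6-tetrabromocyclohexa-2,5-dienone (TBCO) | O=C1C(Br)=CC(Br)(Br)C=C1Br | starting material
14 | (2S)-2-[(2S,3S,5S)-5-bromo-2,6,6-trimethyl-3-(triethylsilyloxy)oxan-2-yl]pent-4-en-1-ol | CC[Si](CC)(CC)O[C@H]1C[C@H](Br)C(C)(C)O[C@@]1(C)[C@@H](CC=C)CO | intermediate
15 | (2R)-2-[(2S,3S,5S)-5-bromo-2,6,6-trimethyl-3-(triethylsilyloxy)oxan-2-yl]pent-4-enal | CC[Si](CC)(CC)O[C@H]1C[C@H](Br)C(C)(C)O[C@@]1(C)[C@@H](CC=C)C=O | intermediate
16 | 2-methylallylboronic acid pinacol ester | CC(=C)CB1OC(C)(C)C(C)(C)O1 | starting material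
17 | (4R,5S)-5-[(2S,3S,5S)-5-bromo-2,6,6-trimethyl-3-(triethylsilyloxy)oxan-2-yl]-2-methylocta-1,7-dien-4-ol | CC[Si](CC)(CC)O[C@H]1C[C@H](Br)C(C)(C)O[C@@]1(C)[C@@H](CC=C)[C@H](O)CC(C)=C | intermediate
18 | tert-butyldimethylsilyl triflate | CC(C)(C)[Si](C)(C)OS(=O)(=O)C(F)(F)F | starting material
19 | O5-tert-butyldimethylsilyl ether of 17 (O8 triethylsilyl) | CC[Si](CC)(CC)O[C@H]1C[C@H](Br)C(C)(C)O[C@@]1(C)[C@@H](CC=C)[C@H](O[Si](C)(C)C(C)(C)C)CC(C)=C | intermediate
20 | (2S,3S,5S)-5-bromo-2-[(4S,5R)-5-(tert-butyldimethylsilyloxy)-7-methylocta-1,7-dien-4-yl]-2,6,6-trimethyloxan-3-ol | O[C@H]1C[C@H](Br)C(C)(C)O[C@@]1(C)[C@@H](CC=C)[C@H](O[Si](C)(C)C(C)(C)C)CC(C)=C | intermediate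
21 | acetic anhydride | CC(=O)OC(C)=O | starting material
22 | (2S,3S,5S)-5-bromo-2-[(4S,5R)-5-(tert-butyldimethylsilyloxy)-7-methylocta-1,7-dien-4-yl]-2,6,6-trimethyloxan-3-yl acetate | CC(=O)O[C@H]1C[C@H](Br)C(C)(C)O[C@@]1(C)[C@@H](CC=C)[C@H](O[Si](C)(C)C(C)(C)C)CC(C)=C | intermediate
23 | sodium periodate | [Na+].[O-]I(=O)(=O)=O | starting material
24 | (2S,3S,5S)-5-bromo-2-[(1S,6R)-6-(tert-butyldimethylsilyloxy)-4-methylcyclohex-3-en-1-yl]-2,6,6-trimethyloxan-3-yl acetate | CC(=O)O[C@H]1C[C@H](Br)C(C)(C)O[C@@]1(C)[C@H]1CC=C(C)C[C@H]1O[Si](C)(C)C(C)(C)C | intermediate (not isolated)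
25 | (2S,3S,5S)-5-bromo-2-[(1S,2R,4R,5S)-2-(tert-butyldimethylsilyloxy)-4,5-dihydroxy-4-methylcyclohexyl]-2,6,6-trimethyloxan-3-yl acetate | CC(=O)O[C@H]1C[C@H](Br)C(C)(C)O[C@@]1(C)[C@H]1C[C@H](O)[C@](C)(O)C[C@H]1O[Si](C)(C)C(C)(C)C | intermediate
26 | thionyl chloride | O=S(Cl)Cl | starting material
27 | 2,3-cyclic sulfite of 25 (mixture at sulfur) | CC(=O)O[C@H]1C[C@H](Br)C(C)(C)O[C@@]1(C)[C@H]1C[C@@H]2OS(=O)O[C@]2(C)C[C@H]1O[Si](C)(C)C(C)(C)C | intermediate (not isolated)
28 | 2,3-cyclic sulfate of 25 | CC(=O)O[C@H]1C[C@H](Br)C(C)(C)O[C@@]1(C)[C@H]1C[C@@H]2OS(=O)(=O)O[C@]2(C)C[C@H]1O[Si](C)(C)C(C)(C)C | intermediate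
29 | lithium bromide | [Li+].[Br-] | starting material
30 | lithium C3-sulfate monoester of bromohydrin 31 | CC(=O)O[C@H]1C[C@H](Br)C(C)(C)O[C@@]1(C)[C@H]1C[C@@H](Br)[C@](C)(OS(=O)(=O)[O-])C[C@H]1O[Si](C)(C)C(C)(C)C.[Li+] | intermediate (not isolated)
31 | (2S,3S,5S)-5-bromo-2-[(1S,2R,4R,5R)-5-bromo-2-(tert-butyldimethylsilyloxy)-4-hydroxy-4-methylcyclohexyl]-2,6,6-trimethyloxan-3-yl acetate | CC(=O)O[C@H]1C[C@H](Br)C(C)(C)O[C@@]1(C)[C@H]1C[C@@H](Br)[C@](C)(O)C[C@H]1O[Si](C)(C)C(C)(C)C | intermediate
32 | C3 chlorosulfite of 31 | CC(=O)O[C@H]1C[C@H](Br)C(C)(C)O[C@@]1(C)[C@H]1C[C@@H](Br)[C@](C)(OS(=O)Cl)C[C@H]1O[Si](C)(C)C(C)(C)C | intermediate (not isolated)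
33 | (2S,3S,5S)-5-bromo-2-[(1S,2R,4R,5R)-5-bromo-2-(tert-butyldimethylsilyloxy)-4-chloro-4-methylcyclohexyl]-2,6,6-trimethyloxan-3-yl acetate | CC(=O)O[C@H]1C[C@H](Br)C(C)(C)O[C@@]1(C)[C@H]1C[C@@H](Br)[C@](C)(Cl)C[C@H]1O[Si](C)(C)C(C)(C)C | intermediate
34 | (2S,3S,5S)-5-bromo-2-[(1S,2R,4R,5R)-5-bromo-4-chloro-2-hydroxy-4-methylcyclohexyl]-2,6,6-trimethyloxan-3-yl acetate | CC(=O)O[C@H]1C[C@H](Br)C(C)(C)O[C@@]1(C)[C@H]1C[C@@H](Br)[C@](C)(Cl)C[C@H]1O | target

Total step count: 17. Longest linear sequence: 17 steps (from 1).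

Steps most likely to fail

Step 16 (tertiary alcohol to tertiary chloride). Proton loss from the tertiary cation (elimination) may outrun the return of chloride, or the neighbouring bromine may bridge so that chloride enters at C2 and the halogens change places. The fallback sets out from 31 and accepts the elimination. Burgess reagent (benzene, 50 °C, syn-elimination, mainly towards the methyl group) should give the exocyclic olefin F1, with the equatorial C2 bromine kept. Anhydrous HCl in CH2Cl2 at −78 °C then adds in the Markovnikov sense: protonation of the methylene carbon regenerates the C3 cation, and chloride should enter from the open lower face, anti to the C2 bromine and to the C5 silyloxy group. The route is rejoined at 33.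

Step 15 (bromide opening of the cyclic sulfate). Bromide must reach C2 from the crowded upper face, next to a fully substituted carbon, so substitution may be slow and be overtaken by ionisation of the tertiary C3–O bond or by elimination. The fallback sets out from 25 and sets the C2 centre by hydrogen delivery to the open lower face instead. Dess–Martin oxidation of the secondary C2 hydroxyl should give the alpha-hydroxy ketone F2. Hydrazine hydrate in ethanol gives the hydrazone F3. CuBr2 and LiOtBu in THF convert it, with loss of nitrogen, into the geminal dibromide F4. Bu3SnH (1.0 equiv) with Et3B/air in toluene at −78 °C removes one bromine; the alpha-bromo radical should take its hydrogen from the lower face, away from the axial C3 methyl and the C5 silyloxy group, which leaves bromine equatorial. The route is rejoined at 31.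

Step 7 (bromoetherification). The tertiary alcohol may attack the inner olefin carbon (five-membered ether), the bromonium ion may form on the other olefin face (C10 epimer), or the reagent may attack the allyl group. The fallback sets out from 12. Hg(OCOCF3)2 in CH3NO2 at 0 °C, then aqueous KBr: the reversible oxymercuration should settle on the six-membered Markovnikov ether with mercury equatorial, the organomercuric bromide F5. Br2 and LiBr in pyridine in the dark then replace mercury by bromine with retention (polar bromodemercuration). The route is rejoined at 14.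

Further compounds
F1 | step 16 | (2S,3S,5S)-5-bromo-2-[(1S,2R,5R)-5-bromo-2-(tert-butyldimethylsilyloxy)-4-methylidenecyclohexyl]-2,6,6-trimethyloxan-3-yl acetate | CC(=O)O[C@H]1C[C@H](Br)C(C)(C)O[C@@]1(C)[C@H]1C[C@@H](Br)C(=C)C[C@H]1O[Si](C)(C)C(C)(C)C
F2 | step 15 | C2 ketone of diol 25 (alpha-hydroxy ketone; C3 hydroxyl and methyl unchanged) | CC(=O)O[C@H]1C[C@H](Br)C(C)(C)O[C@@]1(C)[C@H]1CC(=O)[C@](C)(O)C[C@H]1O[Si](C)(C)C(C)(C)C
F3 | step 15 | hydrazone of F2 | CC(=O)O[C@H]1C[C@H](Br)C(C)(C)O[C@@]1(C)[C@H]1CC(=NN)[C@](C)(O)C[C@H]1O[Si](C)(C)C(C)(C)C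
F4 | step 15 | C2 geminal dibromide derived from F3 | CC(=O)O[C@H]1C[C@H](Br)C(C)(C)O[C@@]1(C)[C@H]1CC(Br)(Br)[C@](C)(O)C[C@H]1O[Si](C)(C)C(C)(C)C
F5 | step 7 | C10 organomercuric bromide analogue of 14 (HgBr in place of Br, same configuration) | CC[Si](CC)(CC)O[C@H]1C[C@H]([Hg]Br)C(C)(C)O[C@@]1(C)[C@@H](CC=C)CO
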